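**Plan**
- Retrosynthesis: remove the two benzyl ethers; then, in the 5-hydroxy-2,2,6,6-tetramethylcyclohex-4-ene-1,3-dione ring (C4 carries the benzylic carbon, C1 is the ketone between the two CMe2 groups), cut the C3–C4 bond and the C1–C2 bond. This leaves a 2,2-dimethyl-3-oxo ester side chain and an isobutyrate on the ortho phenol.
- Next cut the isobutyrate O–acyl bond and the ketone–CMe2 bond (aryl lactone plus methyl isobutyrate enolate), giving a 4-(2-phenylethyl)-3,4-dihydrocoumarin; then cut the aryl–CH bond (phenol plus (E)-5-phenylpent-2-enal). The phenol comes from 2-methylphloroglucinol by C-acylation and O-differentiation.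
- Forward: aryl ketone first; then the benzopyran ring as a temporary ring (lactol, then lactone); this ring is opened by the ester enolate; the carbocyclic trione ring is closed in one operation; debenzylation ends the route.
- Enabling feature: the phenolic oxygen on the aryl carbon ortho to the benzylic methine stands 1,5 to the ketone α-CH2 of the side chain, so an isobutyryl group parked on it reaches that carbon through a six-membered chroman-like transition state. The other α-carbon of that ketone is CMe2, so the CH2 is its only enolizable site, and the finished 1,3,5-trione ring is a stable enolate.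
- Stereochemistry: the single stereocentre is set in step 6 by iminium catalysis ((R)-diphenylprolinol silyl ether, face shielding). It is never α to a carbonyl and is carried unchanged to the target.

Key step: step 10

Remark: the target is treated as the enol tautomer drawn (descriptor R in that tautomer); lactol 11 and the hemiketal form of 15 are each counted together with their open hydroxy-carbonyl form as one compound.

**Step 1**
Reactants: 1 2-methylphloroglucinol (2-methylbenzene-1,3,5-triol); 2 3-phenylpropanoyl chloride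
Product: 3 3-phenyl-1-(2,4,6-trihydroxy-3-methylphenyl)propan-1-one
Conditions: AlCl3 (3.5 equiv), PhNO2, 60 °C; ice, aq. HCl
Reagents that add atoms: none
Why: Friedel–Crafts acylation of the phloroglucinol ring, whose two free positions are equivalent, stops at the monoketone because the acyl group deactivates the ring.

**Step 2**
Reactants: 3 3-phenyl-1-(2,4,6-trihydroxy-3-methylphenyl)propan-1-one
Product: 4 1-[2,6-dihydroxy-4-(methoxymethoxy)-3-methylphenyl]-3-phenylpropan-1-one
Conditions: MOMCl (1.05 equiv), iPr2NEt (1.2 equiv), CH2Cl2, 0 °C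
Reagents that add atoms: chloromethyl methyl ether (MOMCl), COCCl
Why: Under mild base only the hydroxyl para to the ketone, the most acidic one and the one not held in the hydrogen bond to the carbonyl, should be alkylated (regioselective Williamson-type acetal formation).

**Step 3**
Reactants: 4 1-[2,6-dihydroxy-4-(methoxymethoxy)-3-methylphenyl]-3-phenylpropan-1-one
Product: 5 1-[2,6-bis(benzyloxy)-4-(methoxymethoxy)-3-methylphenyl]-3-phenylpropan-1-one
Conditions: BnBr (2.6 equiv), K2CO3 (4 equiv), Bu4NI (cat.), DMF, 60 °C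
Reagents that add atoms: benzyl bromide, BrCc1ccccc1
Why: Williamson benzylation of the two ketone-flanking phenols under forcing carbonate conditions in a dipolar aprotic solvent, which favours O- over C-alkylation.

**Step 4**
Reactants: 5 1-[2,6-bis(benzyloxy)-4-(methoxymethoxy)-3-methylphenyl]-3-phenylpropan-1-one
Product: 6 1-[2,6-bis(benzyloxy)-4-hydroxy-3-methylphenyl]-3-phenylpropan-1-one
Conditions: TsOH·H2O (10 mol %), MeOH–THF, 50 °C
Reagents that add atoms: none
Why: Acid-catalysed transacetalization removes the methoxymethyl group while benzyl ethers and ketone persist, freeing the one phenol that later directs the arylation and carries the tether.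

**Step 5**
Reactants: 7 3-phenylpropanal; 8 (triphenylphosphoranylidene)acetaldehyde
Product: 9 (2E)-5-phenylpent-2-enal
Conditions: toluene, 80 °C
Reagents that add atoms: none
Why: Wittig olefination with a stabilized ylide should give the (E)-enal, with the ylide kept slightly short to avoid a second homologation.

**Step 6**
Reactants: 6 1-[2,6-bis(benzyloxy)-4-hydroxy-3-methylphenyl]-3-phenylpropan-1-one; 9 (2E)-5-phenylpent-2-enal
Product: 11 1-[(4S)-5,7-bis(benzyloxy)-2-hydroxy-8-methyl-4-(2-phenylethyl)-3,4-dihydro-2H-chromen-6-yl]-3-phenylpropan-1-one (mixture of C2 epimers), via open-chain aldehyde 10 (not isolated)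
Conditions: (R)-α,α-diphenylprolinol trimethylsilyl ether (20 mol %), PhCO2H (20 mol %), CH2Cl2, 0 °C → rt
Reagents that add atoms: none
Why: Iminium-catalysed enantioselective Friedel–Crafts alkylation/hemiacetalization of an electron-rich phenol with an enal, in which the arene attacks through its only free ring carbon (ortho to the free hydroxyl) and the diphenyl(silyloxy)methyl group of the (R)-catalyst shields one face of the (E)-iminium ion, so that addition to the open face of the β-carbon should give the (S)-configured benzylic centre.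

**Step 7**
Reactants: 11 1-[(4S)-5,7-bis(benzyloxy)-2-hydroxy-8-methyl-4-(2-phenylethyl)-3,4-dihydro-2H-chromen-6-yl]-3-phenylpropan-1-one
Product: 12 (4S)-5,7-bis(benzyloxy)-8-methyl-4-(2-phenylethyl)-6-(3-phenylpropanoyl)-3,4-dihydro-2H-chromen-2-one
Conditions: Dess–Martin periodinane (1.5 equiv), CH2Cl2, 0 °C → rt
Reagents that add atoms: none
Why: Mild periodinane oxidation of the lactol to the lactone leaves the stereocentre, which is β to the carbonyl, untouched.

**Step 8**
Reactants: 12 (4S)-5,7-bis(benzyloxy)-8-methyl-4-(2-phenylethyl)-6-(3-phenylpropanoyl)-3,4-dihydro-2H-chromen-2-one; 13 methyl 2-methylpropanoate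
Product: 15 methyl (5S)-5-[2,4-bis(benzyloxy)-6-hydroxy-5-methyl-3-(3-phenylpropanoyl)phenyl]-2,2-dimethyl-3-oxo-7-phenylheptanoate, via lithium ester enolate 14 (not isolated)
Conditions: 13 (3.3 equiv), LiN(iPr)2 (3.2 equiv), THF, −78 °C; add 12, −78 → −20 °C; 1 M HCl to pH 5
Reagents that add atoms: none
Why: Crossed Claisen acylation in which the ester enolate adds to the activated aryl lactone carbonyl and the adduct opens with loss of the phenoxide, giving a β-keto ester that has no hydrogen between its carbonyls and a stereocentre that stays β to the new ketone.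

**Step 9**
Reactants: 15 methyl (5S)-5-[2,4-bis(benzyloxy)-6-hydroxy-5-methyl-3-(3-phenylpropanoyl)phenyl]-2,2-dimethyl-3-oxo-7-phenylheptanoate; 16 2-methylpropanoyl chloride
Product: 17 methyl (5S)-5-[2,4-bis(benzyloxy)-5-methyl-6-(2-methylpropanoyloxy)-3-(3-phenylpropanoyl)phenyl]-2,2-dimethyl-3-oxo-7-phenylheptanoate
Conditions: 16 (1.3 equiv), Et3N (2 equiv), DMAP (10 mol %), CH2Cl2, 0 °C → rt
Reagents that add atoms: none
Why: DMAP-catalysed O-acylation of the only free phenol places the isobutyryl unit on the oxygen ortho to the benzylic carbon, which is the tether for the next step.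

**Step 10**
Reactants: 17 methyl (5S)-5-[2,4-bis(benzyloxy)-5-methyl-6-(2-methylpropanoyloxy)-3-(3-phenylpropanoyl)phenyl]-2,2-dimethyl-3-oxo-7-phenylheptanoate
Product: 19 4-[(1R)-1-[2,4-bis(benzyloxy)-6-hydroxy-5-methyl-3-(3-phenylpropanoyl)phenyl]-3-phenylpropyl]-5-hydroxy-2,2,6,6-tetramethylcyclohex-4-ene-1,3-dione, via triketo ester 18 (not isolated)
Conditions: LiN(SiMe3)2 (2.2 equiv), THF, −78 → 0 °C; then LiN(iPr)2 (3.0 equiv), DMPU, −78 → 0 °C; 1 M HCl to pH 5 at 0 °C
Reagents that add atoms: none
Why: Proposed new method: LiN(SiMe3)2 enolizes the chain ketone at its only enolizable carbon (the CH2 next to the benzylic methine), and this carbon attacks the isobutyrate C=O held on the ortho phenolic oxygen through a six-membered chroman-2-olate (6-(enolexo)-exo-trig), which collapses to the C-isobutyryl 1,3-diketonate 18 and the phenoxide; LiN(iPr)2 then removes the isopropyl methine proton, and the tertiary γ-carbon of the resulting diketone dianion adds to the methyl ester on the CMe2 group (6-(enolendo)-exo-trig Dieckmann closure) and expels methoxide to give the cyclohexane-1,3,5-trione as its enolate. The closest known reaction types are the Baker–Venkataraman O-to-C acyl migration of ortho-acyloxyaryl ketones and the γ-acylation of 1,3-diketone dianions by esters, and their combination on an enolate linked through an sp3 carbon is what is new. No stereocentre is created, because the transient centre between the two ketones is erased by enolization and the benzylic stereocentre, β to every carbonyl and without an acidic hydrogen, is carried through unchanged. C- over O-acylation and the choice among the three enolizable sites are secured by the tether, since only the chain enolate carbon reaches the ester through a six-membered transition state (the aryl ketone sits para to the ester oxygen and O-attack would need an eight-membered one). Retro-Michael loss of the new ring is blocked under the basic conditions because the ring is an enolate and would have to leave as a dianion. Any dimethylketene shed by E1cB from the aryl ester enolate should be captured by the same chain enolate and be funnelled to the same product.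

**Step 11**
Reactants: 19 4-[(1R)-1-[2,4-bis(benzyloxy)-6-hydroxy-5-methyl-3-(3-phenylpropanoyl)phenyl]-3-phenylpropyl]-5-hydroxy-2,2,6,6-tetramethylcyclohex-4-ene-1,3-dione
Product: 20 5-hydroxy-2,2,6,6-tetramethyl-4-[(1R)-3-phenyl-1-[2,4,6-trihydroxy-3-methyl-5-(3-phenylpropanoyl)phenyl]propyl]cyclohex-4-ene-1,3-dione (CNP0236721.1)
Conditions: H2 (1 atm), Pd/C (10 wt %), EtOAc–MeOH, rt
Reagents that add atoms: none
Why: Neutral hydrogenolysis of the two benzyl ethers, under which the hydrogen-bonded aryl ketone, the enolized trione and the benzylic stereocentre (no acid or base to start a retro-Michael cleavage) should persist.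

**Compound list**
1 | 2-methylbenzene-1,3,5-triol (2-methylphloroglucinol) | Cc1c(O)cc(O)cc1O | starting material
2 | 3-phenylpropanoyl chloride | O=C(Cl)CCc1ccccc1 | starting material
3 | 3-phenyl-1-(2,4,6-trihydroxy-3-methylphenyl)propan-1-one | Cc1c(O)cc(O)c(C(=O)CCc2ccccc2)c1O | intermediate
4 | 1-[2,6-dihydroxy-4-(methoxymethoxy)-3-methylphenyl]-3-phenylpropan-1-one | Cc1c(OCOC)cc(O)c(C(=O)CCc2ccccc2)c1O | intermediate
5 | 1-[2,6-bis(benzyloxy)-4-(methoxymethoxy)-3-methylphenyl]-3-phenylpropan-1-one | Cc1c(OCOC)cc(OCc2ccccc2)c(C(=O)CCc2ccccc2)c1OCc1ccccc1 | intermediate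
6 | 1-[2,6-bis(benzyloxy)-4-hydroxy-3-methylphenyl]-3-phenylpropan-1-one | Cc1c(O)cc(OCc2ccccc2)c(C(=O)CCc2ccccc2)c1OCc1ccccc1 | intermediate
7 | 3-phenylpropanal | O=CCCc1ccccc1 | starting material
8 | (triphenylphosphoranylidene)acetaldehyde | O=CC=P(c1ccccc1)(c1ccccc1)c1ccccc1 | starting material
9 | (2E)-5-phenylpent-2-enal | O=C/C=C/CCc1ccccc1 | intermediate
10 | (3S)-3-[2,4-bis(benzyloxy)-6-hydroxy-5-methyl-3-(3-phenylpropanoyl)phenyl]-5-phenylpentanal | O=CC[C@H](CCc1ccccc1)c1c(O)c(C)c(OCc2ccccc2)c(C(=O)CCc2ccccc2)c1OCc1ccccc1 | intermediate (not isolated)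
11 | 1-[(4S)-5,7-bis(benzyloxy)-2-hydroxy-8-methyl-4-(2-phenylethyl)-3,4-dihydro-2H-chromen-6-yl]-3-phenylpropan-1-one | OC1C[C@H](CCc2ccccc2)c2c(OCc3ccccc3)c(C(=O)CCc3ccccc3)c(OCc3ccccc3)c(C)c2O1 | intermediate
12 | (4S)-5,7-bis(benzyloxy)-8-methyl-4-(2-phenylethyl)-6-(3-phenylpropanoyl)-3,4-dihydro-2H-chromen-2-one | O=C1C[C@H](CCc2ccccc2)c2c(OCc3ccccc3)c(C(=O)CCc3ccccc3)c(OCc3ccccc3)c(C)c2O1 | intermediate
13 | methyl 2-methylpropanoate (methyl isobutyrate) | COC(=O)C(C)C | starting material
14 | lithium 1-methoxy-2-methylprop-1-en-1-olate | [Li+].[O-]C(OC)=C(C)C | intermediate (not isolated)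
15 | methyl (5S)-5-[2,4-bis(benzyloxy)-6-hydroxy-5-methyl-3-(3-phenylpropanoyl)phenyl]-2,2-dimethyl-3-oxo-7-phenylheptanoate | COC(=O)C(C)(C)C(=O)C[C@H](CCc1ccccc1)c1c(O)c(C)c(OCc2ccccc2)c(C(=O)CCc2ccccc2)c1OCc1ccccc1 | intermediate
16 | 2-methylpropanoyl chloride (isobutyryl chloride) | CC(C)C(=O)Cl | starting material
17 | methyl (5S)-5-[2,4-bis(benzyloxy)-5-methyl-6-(2-methylpropanoyloxy)-3-(3-phenylpropanoyl)phenyl]-2,2-dimethyl-3-oxo-7-phenylheptanoate | COC(=O)C(C)(C)C(=O)C[C@H](CCc1ccccc1)c1c(OC(=O)C(C)C)c(C)c(OCc2ccccc2)c(C(=O)CCc2ccccc2)c1OCc1ccccc1 | intermediate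
18 | methyl 4-[(1S)-1-[2,4-bis(benzyloxy)-6-hydroxy-5-methyl-3-(3-phenylpropanoyl)phenyl]-3-phenylpropyl]-2,2,6-trimethyl-3,5-dioxoheptanoate (C4 not defined, present as its enolate) | COC(=O)C(C)(C)C(=O)C(C(=O)C(C)C)[C@H](CCc1ccccc1)c1c(O)c(C)c(OCc2ccccc2)c(C(=O)CCc2ccccc2)c1OCc1ccccc1 | intermediate (not isolated)
19 | 4-[(1R)-1-[2,4-bis(benzyloxy)-6-hydroxy-5-methyl-3-(3-phenylpropanoyl)phenyl]-3-phenylpropyl]-5-hydroxy-2,2,6,6-tetramethylcyclohex-4-ene-1,3-dione | Cc1c(OCc2ccccc2)c(C(=O)CCc2ccccc2)c(OCc2ccccc2)c([C@@H](CCc2ccccc2)C2=C(O)C(C)(C)C(=O)C(C)(C)C2=O)c1O | intermediate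
20 | 5-hydroxy-2,2,6,6-tetramethyl-4-[(1R)-3-phenyl-1-[2,4,6-trihydroxy-3-methyl-5-(3-phenylpropanoyl)phenyl]propyl]cyclohex-4-ene-1,3-dione | Cc1c(O)c(C(=O)CCc2ccccc2)c(O)c([C@@H](CCc2ccccc2)C2=C(O)C(C)(C)C(=O)C(C)(C)C2=O)c1O | target

Total step count: 11
Longest linear sequence: 10 steps (steps 1, 2, 3, 4, 6, 7, 8, 9, 10, 11)

**Steps most likely to fail**

Step 10. The fourth deprotonation, at the isopropyl methine of the crowded diketonate, may not take place, or the hindered ester may resist attack. The sequence would then stall after the acyl transfer, or the diketonate oxygen would close onto the ester instead of the carbon. The fallback uses known chemistry, sets out from lactone 12 and returns at 19. Commercial 2,2,4,4-tetramethylcyclobutane-1,3-dione is opened with NaOMe (cat.) in MeOH to methyl 2,2,4-trimethyl-3-oxopentanoate F1. Deprotonation with LiN(iPr)2 in THF at −78 °C gives lithium 5-methoxy-2,4,4-trimethyl-5-oxopent-2-en-3-olate F2, which is C-acylated by the aryl lactone 12 (crossed Claisen acylation with phenoxide as leaving group). This should give methyl (7S)-7-[2,4-bis(benzyloxy)-6-hydroxy-5-methyl-3-(3-phenylpropanoyl)phenyl]-2,2,4,4-tetramethyl-3,5-dioxo-9-phenylnonanoate F3. NaOMe in MeOH (or NaH in THF) then closes the ring by an ordinary Dieckmann condensation of the CH2 enolate onto the methyl ester, which needs no dianion and should give 19.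

Step 6. Arylation by the acyl-deactivated, crowded phenol may be slow, the enal may be diverted into dienamine chemistry, and facial selectivity may be poor with an aliphatic enal. The fallback sets out from 6 and 7 and returns at 12, replacing steps 6 and 7. Knoevenagel condensation of 7 with Meldrum's acid gives 2,2-dimethyl-5-(3-phenylpropylidene)-1,3-dioxane-4,6-dione F4. Heating F4 with 6 in pyridine at 80 °C should give the racemic lactone (4RS)-5,7-bis(benzyloxy)-8-methyl-4-(2-phenylethyl)-6-(3-phenylpropanoyl)-3,4-dihydro-2H-chromen-2-one F5 by conjugate arylation and lactonization with loss of acetone and carbon dioxide. Preparative chromatography on a chiral stationary phase then separates 12 from the (4R)-enantiomer F6.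

Step 8. The hindered, tetrasubstituted ester enolate may act as a base instead of a nucleophile (enolization of the lactone and ring fragmentation), or the liberated keto group may be attacked a second time. The fallback sets out from 12 and returns at 15. Me(MeO)NH·HCl and AlMe3 in CH2Cl2 at 0 °C open the lactone to (3S)-3-[2,4-bis(benzyloxy)-6-hydroxy-5-methyl-3-(3-phenylpropanoyl)phenyl]-N-methoxy-N-methyl-5-phenylpentanamide F7, which is used without storage. Excess lithium ester enolate 14 adds to F7 to give a chelated tetrahedral adduct that cannot react further and releases 15 on acidic work-up.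

Further compounds
F1 | step 10 | methyl 2,2,4-trimethyl-3-oxopentanoate | COC(=O)C(C)(C)C(=O)C(C)C
F2 | step 10 | lithium 5-methoxy-2,4,4-trimethyl-5-oxopent-2-en-3-olate | [Li+].[O-]C(=C(C)C)C(C)(C)C(=O)OC
F3 | step 10 | methyl (7S)-7-[2,4-bis(benzyloxy)-6-hydroxy-5-methyl-3-(3-phenylpropanoyl)phenyl]-2,2,4,4-tetramethyl-3,5-dioxo-9-phenylnonanoate | COC(=O)C(C)(C)C(=O)C(C)(C)C(=O)C[C@H](CCc1ccccc1)c1c(O)c(C)c(OCc2ccccc2)c(C(=O)CCc2ccccc2)c1OCc1ccccc1
F4 | step 6 | 2,2-dimethyl-5-(3-phenylpropylidene)-1,3-dioxane-4,6-dione | CC1(C)OC(=O)C(=CCCc2ccccc2)C(=O)O1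
F5 | step 6 | (4RS)-5,7-bis(benzyloxy)-8-methyl-4-(2-phenylethyl)-6-(3-phenylpropanoyl)-3,4-dihydro-2H-chromen-2-one (racemate) | O=C1CC(CCc2ccccc2)c2c(OCc3ccccc3)c(C(=O)CCc3ccccc3)c(OCc3ccccc3)c(C)c2O1
F6 | step 6 | (4R)-5,7-bis(benzyloxy)-8-methyl-4-(2-phenylethyl)-6-(3-phenylpropanoyl)-3,4-dihydro-2H-chromen-2-one | O=C1C[C@@H](CCc2ccccc2)c2c(OCc3ccccc3)c(C(=O)CCc3ccccc3)c(OCc3ccccc3)c(C)c2O1
F7 | step 8 | (3S)-3-[2,4-bis(benzyloxy)-6-hydroxy-5-methyl-3-(3-phenylpropanoyl)phenyl]-N-methoxy-N-methyl-5-phenylpentanamide | CON(C)C(=O)C[C@H](CCc1ccccc1)c1c(O)c(C)c(OCc2ccccc2)c(C(=O)CCc2ccccc2)c1OCc1ccccc1
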